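The flask you take over holds 20 mM of starting material in the first phase and 20.0 mM of reagent in the second, half the reagent of the summer run.

| flask | starting material | reagent in the second phase | remark | time | volume of the second phase over the first |
|---|---|---|---|---|---|
| summer | 20 mM | 40 mM | run made earlier |  |  |
| flask | 20 mM | 20.0 mM |  | 6.0 min | 1.0 |

summer run (percent of the starting material charged)

| time / s | target / % | starting material / % |
|---|---|---|
| 10.0 | 1.4 | 97.3 |
| 12.0 | 1.6 | 96.0 |
| 30.0 | 5.6 | 87.0 |
| 80.0 | 7.7 | 59.8 |

(each reading ± 0.5 percentage points)

- what is said of target includes product in the second phase
- in the second phase: reagent in the second phase, product in the second phase; everything else is in the first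
- charges count per volume of the first phase; a concentration in a rate is the amount of a species over the volume of its own phase; every rate counts per litre of the first phase
- the earlier runs hold the two phases in the same ratio of volumes as the flask asked about

1. target and product in the second phase together at 6.0 min, in percent of the starting material charged
2. part of the starting material charged that has reacted at 6.0 min

From the last summer reading, take the logarithmic fall of starting material per unit of reagent charge and time; at fixed reagent this is a pseudo-first-order constant per mM. I call it the reagent pace 0.00964 mM⁻¹ min⁻¹. It assumes first order in reagent, which one run cannot test.

For your flask, with [reagent in the second phase] at its charge: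

pace × [reagent in the second phase] × time = 1.16

reacted if the reagent never fell = 68.6 %

reacted if each starting material uses one reagent = 53.6 %

The reagent does fall, and the summer pace already carries some of that fall, so I expect your flask to lie between these, near 61.1 %. I reckon no figure for the target. Do not add reagent: this reckoning counts its charge.

The forecast says 62 % reacted and 2.9 % target, also “Assuming first order in reagent”, but with about 2 starting material lost per reagent where I take one.

The flask gives 62.6 % reacted and 6.50 % target.

    reagent in the reaction phase ⇌ reagent in the second phase, rate k1*([reagent in the reaction phase] - [reagent in the second phase]/K1) per volume of the first phase (partition coefficient = 1.74, kL = 0.0296 s⁻¹)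
    starting material + reagent in the reaction phase → target (k = 1.06 M⁻¹ s⁻¹)
    target ⇌ product in the second phase, rate k3*([target] - [product in the second phase]/K3) per volume of the first phase (partition coefficient = 16.1, kL = 0.0138 s⁻¹)
    target → decomposed product (k = 0.0449 s⁻¹)
    starting material → decomposition product (k = 1.58 × 10⁻⁵ s⁻¹)
    reagent in the reaction phase ⇌ dormant form (K = 1.10, k = 0.0323 s⁻¹)
    target → over-reaction product (k = 0.0646 s⁻¹)

This flask's own pace comes to 0.00819 mM⁻¹ min⁻¹ against the summer 0.00964 mM⁻¹ min⁻¹, with reagent in the second phase down to 18.0 % of its charge. The same flask stopped at 1.5 min has 75.2 % starting material left, and the summer pace gives 74.9 %. Target stays low in this flask partly because of the drag of the passage of target into product in the second phase, a larger effect on it than any other tried: this flask without that drag gives 18.3 % instead of 6.50 %.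

The data are calculated with constants of no real substance.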